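**Plan**
1. Numbering: the five-membered carbocycle is C1 (CH bearing acetyl), C2 (CH2), C3 (quaternary carbon shared by all three rings), C7 (CH) and C8 (CMe2). C4 is the one-carbon keto bridge, C5 the methyl-bearing bridgehead and C6 a CH2. C9 and C11 are the ketones on either side of C10, which carries prenyl and isobutyryl.
2. Enabling feature: C3 lies between the C4 and C11 carbonyl groups, so a radical at C3 is stabilised and electrophilic, and the C7–C8 edge is the former C=C of a prenyl group on C5. The carbocycle C1–C2–C3–C7–C8 is therefore grown from a spiro vinylcyclopropane C1–C2–C3 by inserting C7=C8 into its C1–C3 bond, rather than closed as a five-membered ring.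
3. Cuts, in retrosynthetic order: acetyl back to vinyl; C10–prenyl; C3–C7 and C1–C8 (with C1–C3 restored); C3–C1 and C3–C2; C9–C10; C3–C4; C5–prenyl.
4. Forward order: quaternary malonate, open-chain tetracarbonyl ester, six-membered trione ring, three-membered spiro ring. One radical chain step then gives the cyclopentanone ring and the enlarged carbocycle, followed by C10 prenylation and Wacker oxidation.
5. Stereochemistry: C5 comes from an asymmetric phase-transfer prenylation. C3, C7 and C1 are relayed from C5 in the key step. C10 comes from attack on the enolate face turned away from the C6–C7 bridge.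

Key step: step 8

Assumption: the (R,R)-configured phase-transfer catalyst is taken to give the (R)-malonate (its commercial mirror image is used if the sense of induction is the opposite), and enolised polycarbonyl compounds are drawn as one tautomer.

**Step 1**
Reactants: 1 2,2,5-trimethyl-1,3-dioxane-4,6-dione; 2 tert-butanol
Product: 3 3-tert-butoxy-2-methyl-3-oxopropanoic acid (racemic)
Conditions: t-BuOH (solvent), reflux
Reagents that add atoms: none
Why: Alcoholysis of the Meldrum's acid ring by the hindered alcohol should stop at the half ester because the carboxylic acid formed is unreactive, and the CH(CH3) centre is of no consequence since it is enolised in step 3.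

**Step 2**
Reactants: 3 3-tert-butoxy-2-methyl-3-oxopropanoic acid; 4 2,2-diphenylethanol
Product: 5 1-tert-butyl 3-(2,2-diphenylethyl) 2-methylpropanedioate (racemic)
Conditions: DCC, DMAP (cat.), CH2Cl2, 0 °C to rt
Reagents that add atoms: none
Why: Steglich esterification of a malonic half acid with a primary alcohol runs under neutral conditions, leaves the tert-butyl ester intact and gives the mixed diester whose two unlike ester groups the chiral catalyst of step 3 can tell apart.

**Step 3**
Reactants: 5 1-tert-butyl 3-(2,2-diphenylethyl) 2-methylpropanedioate; 6 1-bromo-3-methylbut-2-ene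
Product: 7 1-tert-butyl 3-(2,2-diphenylethyl) (2R)-2-methyl-2-(3-methylbut-2-en-1-yl)propanedioate
Conditions: (R,R)-3,4,5-trifluorophenyl-NAS bromide (N-spiro binaphthyl ammonium salt, 5 mol %), 50% aq KOH, toluene, −40 °C
Reagents that add atoms: none
Why: In this asymmetric phase-transfer alkylation of an α-methylmalonate with an allylic bromide, the enolate pairs with the chiral ammonium cation, which shields one enantiotopic face, so the quaternary centre C5 is set here as R.

**Step 4**
Reactants: 7 1-tert-butyl 3-(2,2-diphenylethyl) (2R)-2-methyl-2-(3-methylbut-2-en-1-yl)propanedioate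
Product: 9 (2S)-3-(2,2-diphenylethoxy)-2-methyl-2-(3-methylbut-2-en-1-yl)-3-oxopropanoic acid, via trimethylsilyl ester 8 (not isolated)
Conditions: TMSOTf, 2,6-lutidine, CH2Cl2, 0 °C; then pH 4 buffer
Reagents that add atoms: none
Why: Silyl triflate cleavage of a tert-butyl ester (loss of 2-methylpropene, then hydrolysis of the silyl ester) needs no free protic acid, so the prenyl alkene should be neither protonated nor lactonised, the primary ester stays, and quaternary C5 cannot epimerise (the descriptor changes only through the priority rules).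

**Step 5**
Reactants: 9 (2S)-3-(2,2-diphenylethoxy)-2-methyl-2-(3-methylbut-2-en-1-yl)-3-oxopropanoic acid; 10 5-methylhexane-2,4-dione
Product: 13 2,2-diphenylethyl (2S)-2,8-dimethyl-2-(3-methylbut-2-en-1-yl)-3,5,7-trioxononanoate, via acyl imidazolide 11 (not isolated), via dilithio dianion 12 (not isolated)
Conditions: 9, CDI, THF, rt; separately 10 (3 equiv), LDA (6 equiv), THF, −78 to 0 °C; combine at −78 °C, warm to 0 °C; aq HCl
Reagents that add atoms: none
Why: Claisen-type acylation of a β-diketone dianion at its terminal, more basic carbon joins C3 to C4, because the acyl donor has no α-hydrogen, the imidazolide is far more electrophilic than the alkyl ester, and the excess dianion takes up the acidic product and the imidazole.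

**Step 6**
Reactants: 13 2,2-diphenylethyl (2S)-2,8-dimethyl-2-(3-methylbut-2-en-1-yl)-3,5,7-trioxononanoate
Product: 14 (6S)-3,5-dihydroxy-6-methyl-6-(3-methylbut-2-en-1-yl)-2-(2-methylpropanoyl)cyclohexa-2,4-dien-1-one
Conditions: KOtBu (3 equiv), THF, 0 to 50 °C; aq HCl
Reagents that add atoms: none
Why: In this Dieckmann-type cyclisation (6-exo-trig) C10 is the only carbanion that can reach the C9 ester through a six-membered transition state, any enol lactone from O-acylation reopens under the alkoxide, and formation of the strongly acidic β-triketone enolate drives the closure while quaternary C5 is untouched.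

**Step 7**
Reactants: 14 (6S)-3,5-dihydroxy-6-methyl-6-(3-methylbut-2-en-1-yl)-2-(2-methylpropanoyl)cyclohexa-2,4-dien-1-one; 15 (E)-1,4-dibromobut-2-ene
Product: 16 (5R)-1-ethenyl-6-hydroxy-5-methyl-5-(3-methylbut-2-en-1-yl)-7-(2-methylpropanoyl)spiro[2.5]oct-6-ene-4,8-dione (mixture of isomers at the two cyclopropane stereocentres)
Conditions: Cs2CO3, DMF, 0 °C to rt, short reaction time
Reagents that add atoms: none
Why: Double alkylation of an active methylene with a 1,4-dihalobut-2-ene (SN2, then intramolecular SN2' in the 3-exo mode) is the standard entry to 2-vinylcyclopropane-1,1-dicarbonyl compounds, C3 is the carbon at which dearomatised acylphloroglucinol dianions take up allylic bromides, and the two new stereocentres need no control because step 8 erases or resets them.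

**Step 8**
Reactants: 16 (5R)-1-ethenyl-6-hydroxy-5-methyl-5-(3-methylbut-2-en-1-yl)-7-(2-methylpropanoyl)spiro[2.5]oct-6-ene-4,8-dione
Product: 17 (1R,3R,5R,7R)-3-ethenyl-8-hydroxy-4,4,7-trimethyl-9-(2-methylpropanoyl)tricyclo[5.3.1.0^1,5]undec-8-ene-10,11-dione (C8 exo on C7, that is syn to the C4 bridge; vinyl cis to H-7)
Conditions: PhSSPh (20 mol %), 400 nm LED, degassed benzene (0.01 M), 25 °C
Reagents that add atoms: none
Why: The phenylthiyl radical adds reversibly to both alkenes, but only the adduct at the vinyl CH2 is a cyclopropylcarbinyl radical, and its β-scission breaks C1–C3 rather than C1–C2 because only that bond releases the ring strain into a C3 radical delocalised over the C4 and C11 carbonyl groups. This electrophilic radical adds 5-exo-trig to C7, the less substituted end of the electron-rich prenyl C=C on C5, which closes the cyclopentanone C3–C4–C5–C6–C7 and with it the bicyclo[3.2.1]octane; the tertiary C8 radical then adds 5-exo-trig to C1 of the allyl sulfide, and β-loss of the thiyl radical restores the vinyl group and carries the chain, so the three-membered ring C1–C2–C3 has grown by C7 and C8 into the five-membered ring. The closest known reaction type is the thiyl-radical-catalysed (3+2) annulation of 2-vinylcyclopropane-1,1-dicarbonyl compounds with electron-rich alkenes, and the two closures match the oxidative 5-exo/5-exo cascades known for dearomatised prenylated acylphloroglucinols. C3 is fixed by C5 because the short C4 link lets the prenyl chain reach only the radical face on which it stands; C7 is fixed because the CMe2 terminus turns away from the C9–C10–C11 bridge (exo), the only orientation from which C8 can reach C1; C1 is fixed because the sulfide-bearing end of the acceptor alkene points to the convex face of the forming cis-bicyclo[3.3.0]octane, cis to H-7. All cyclopropane isomers of 16 converge because their stereocentres vanish on ring opening. High dilution, the absence of a thiol hydrogen donor and room-temperature photoinitiation should keep hydrothiolation, phenylthio transfer from the disulfide and thermal isomerisation of 16 slower than the two cyclisations.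

**Step 9**
Reactants: 17 (1R,3R,5R,7R)-3-ethenyl-8-hydroxy-4,4,7-trimethyl-9-(2-methylpropanoyl)tricyclo[5.3.1.0^1,5]undec-8-ene-10,11-dione; 18 3-methylbut-2-en-1-yl acetate
Product: 19 (1R,3R,5R,7S,9S)-3-ethenyl-4,4,7-trimethyl-9-(3-methylbut-2-en-1-yl)-9-(2-methylpropanoyl)tricyclo[5.3.1.0^1,5]undecane-8,10,11-trione
Conditions: Pd(PPh3)4 (5 mol %), Et3N (1.1 equiv), THF, 50 °C
Reagents that add atoms: none
Why: In this Tsuji–Trost allylic alkylation the soft ammonium enolate of the acidic β-triketone attacks the unsubstituted terminus of the 1,1-dimethylallyl palladium complex, O-prenyl isomers re-ionise under zerovalent palladium and drain to the C-alkylated product, and the electrophile reaches C10 on the face syn to the C4 keto bridge because the endo hydrogens of the C6–C7 bridge shield the other face, which sets C10 as S.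

**Step 10**
Reactants: 19 (1R,3R,5R,7S,9S)-3-ethenyl-4,4,7-trimethyl-9-(3-methylbut-2-en-1-yl)-9-(2-methylpropanoyl)tricyclo[5.3.1.0^1,5]undecane-8,10,11-trione
Product: 20 (1R,3S,5R,7S,9S)-3-acetyl-4,4,7-trimethyl-9-(3-methylbut-2-en-1-yl)-9-(2-methylpropanoyl)tricyclo[5.3.1.0^1,5]undecane-8,10,11-trione (CNP0322535.2)
Conditions: PdCl2 (10 mol %), CuCl (20 mol %), O2 (1 atm), DMF/H2O 7:1, rt
Reagents that add atoms: water, O
Why: Wacker–Tsuji oxidation hydroxypalladates the monosubstituted vinyl group in the Markovnikov sense and leaves the trisubstituted prenyl alkene alone, no enol oxygen remains after step 9 to compete by oxypalladation, and C1 keeps its geometry with the acetyl group on the convex face (the descriptor changes only through the priority rules).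

**Compound list**
1 | 2,2,5-trimethyl-1,3-dioxane-4,6-dione | CC1C(=O)OC(C)(C)OC1=O | starting material
2 | tert-butanol | CC(C)(C)O | starting material
3 | 3-tert-butoxy-2-methyl-3-oxopropanoic acid (racemic) | CC(C(=O)O)C(=O)OC(C)(C)C | intermediate
4 | 2,2-diphenylethanol | OCC(c1ccccc1)c1ccccc1 | starting material
5 | 1-tert-butyl 3-(2,2-diphenylethyl) 2-methylpropanedioate (racemic) | CC(C(=O)OC(C)(C)C)C(=O)OCC(c1ccccc1)c1ccccc1 | intermediate
6 | 1-bromo-3-methylbut-2-ene | CC(C)=CCBr | starting material
7 | 1-tert-butyl 3-(2,2-diphenylethyl) (2R)-2-methyl-2-(3-methylbut-2-en-1-yl)propanedioate | CC(C)(C)OC(=O)[C@](C)(CC=C(C)C)C(=O)OCC(c1ccccc1)c1ccccc1 | intermediate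
8 | 1-(2,2-diphenylethyl) 3-trimethylsilyl (2R)-2-methyl-2-(3-methylbut-2-en-1-yl)propanedioate | C[Si](C)(C)OC(=O)[C@](C)(CC=C(C)C)C(=O)OCC(c1ccccc1)c1ccccc1 | intermediate
9 | (2S)-3-(2,2-diphenylethoxy)-2-methyl-2-(3-methylbut-2-en-1-yl)-3-oxopropanoic acid | OC(=O)[C@](C)(CC=C(C)C)C(=O)OCC(c1ccccc1)c1ccccc1 | intermediate
10 | 5-methylhexane-2,4-dione | CC(=O)CC(=O)C(C)C | starting material
11 | 2,2-diphenylethyl (2S)-3-(1H-imidazol-1-yl)-2-methyl-2-(3-methylbut-2-en-1-yl)-3-oxopropanoate | O=C(n1ccnc1)[C@](C)(CC=C(C)C)C(=O)OCC(c1ccccc1)c1ccccc1 | intermediate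
12 | dilithium 5-methylhexa-1,3-diene-2,4-diolate (dianion of 10) | [Li+].[Li+].C=C([O-])C=C([O-])C(C)C | intermediate
13 | 2,2-diphenylethyl (2S)-2,8-dimethyl-2-(3-methylbut-2-en-1-yl)-3,5,7-trioxononanoate | CC(C)C(=O)CC(=O)CC(=O)[C@](C)(CC=C(C)C)C(=O)OCC(c1ccccc1)c1ccccc1 | intermediate
14 | (6S)-3,5-dihydroxy-6-methyl-6-(3-methylbut-2-en-1-yl)-2-(2-methylpropanoyl)cyclohexa-2,4-dien-1-one | CC(C)C(=O)C1=C(O)C=C(O)[C@](C)(CC=C(C)C)C1=O | intermediate
15 | (E)-1,4-dibromobut-2-ene | BrC/C=C/CBr | starting material
16 | (5R)-1-ethenyl-6-hydroxy-5-methyl-5-(3-methylbut-2-en-1-yl)-7-(2-methylpropanoyl)spiro[2.5]oct-6-ene-4,8-dione (cyclopropane centres undefined) | C=CC1CC12C(=O)[C@](C)(CC=C(C)C)C(O)=C(C(=O)C(C)C)C2=O | intermediate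
17 | (1R,3R,5R,7R)-3-ethenyl-8-hydroxy-4,4,7-trimethyl-9-(2-methylpropanoyl)tricyclo[5.3.1.0^1,5]undec-8-ene-10,11-dione | C=C[C@H]1C[C@]23C(=O)[C@](C)(C[C@@H]2C1(C)C)C(O)=C(C(=O)C(C)C)C3=O | intermediate
18 | 3-methylbut-2-en-1-yl acetate | CC(=O)OCC=C(C)C | starting material
19 | (1R,3R,5R,7S,9S)-3-ethenyl-4,4,7-trimethyl-9-(3-methylbut-2-en-1-yl)-9-(2-methylpropanoyl)tricyclo[5.3.1.0^1,5]undecane-8,10,11-trione | C=C[C@H]1C[C@]23C(=O)[C@](C)(C[C@@H]2C1(C)C)C(=O)[C@](CC=C(C)C)(C(=O)C(C)C)C3=O | intermediate
20 | (1R,3S,5R,7S,9S)-3-acetyl-4,4,7-trimethyl-9-(3-methylbut-2-en-1-yl)-9-(2-methylpropanoyl)tricyclo[5.3.1.0^1,5]undecane-8,10,11-trione | CC(=O)[C@H]1C[C@]23C(=O)[C@](C)(C[C@@H]2C1(C)C)C(=O)[C@](CC=C(C)C)(C(=O)C(C)C)C3=O | target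

**Totals**
Total step count: 10. Longest linear sequence: 10 steps (from 1).

**Steps most likely to fail**

Step 8. The spiro-activated vinylcyclopropane may isomerise before the chain is carried, either by ring opening through oxygen to a dihydrofuran or by a [3,3] shift to a dihydrooxepine. The tertiary radical may also be intercepted by the disulfide before the second closure, or that closure may show poor facial selectivity. The fallback splits the event into an ionic opening and an oxidative radical bicyclisation.
- It sets out from 16, which is opened with PhSH under Pd(PPh3)4 catalysis in THF. The thiolate attacks the less hindered terminus of the allyl palladium zwitterion.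
- This should give (6S)-3,5-dihydroxy-6-methyl-6-(3-methylbut-2-en-1-yl)-2-(2-methylpropanoyl)-4-[(2E)-4-(phenylsulfanyl)but-2-en-1-yl]cyclohexa-2,4-dien-1-one F1.
- Oxidation of its enol with Mn(OAc)3·2H2O in AcOH forms the same C3 radical by way of the trivalent manganese enolate. The two 5-exo closures and the β-loss of the thiyl radical follow, and the sequence comes back to the route at 17.

Step 7. The second alkylation may close through an enolate oxygen to a vinyl dihydrofuran, or bromide may reopen the activated ring and let the system drain to that isomer. The fallback builds the three-membered ring on an open-chain β-keto ester, where closure through carbon is the rule, and forms the six-membered ring afterwards.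
- It sets out from 9, which is activated as 11 and homologated by the Masamune–Brooks method (potassium 3-methoxy-3-oxopropanoate, MgCl2, Et3N, THF) to 1-(2,2-diphenylethyl) 5-methyl (2S)-2-methyl-2-(3-methylbut-2-en-1-yl)-3-oxopentanedioate F2.
- Treatment with 15 and K2CO3 in DMF should give 2,2-diphenylethyl (2S)-3-[2-ethenyl-1-(methoxycarbonyl)cyclopropyl]-2-methyl-2-(3-methylbut-2-en-1-yl)-3-oxopropanoate F3.
- A double Claisen condensation with excess lithium enolate of 3-methylbutan-2-one (LDA, THF, −78 °C to rt) then inserts C10 between the two ester carbons, in whichever order they react. The sequence comes back to the route at 16.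

Step 9. The triketone enolate may be alkylated on oxygen, the allyl complex may be attacked at its branched terminus, reversible C–C ionisation may erode the kinetic product, or facial selectivity may be poor. The fallback forms the C10–C bond by a sigmatropic shift instead of an intermolecular alkylation.
- It sets out from 17, which is O-alkylated with 3-chloro-3-methylbut-1-yne (DBU, CuCl2·2H2O cat., MeCN, 0 °C) to (1R,3R,5R,7R)-3-ethenyl-4,4,7-trimethyl-8-[(2-methylbut-3-yn-2-yl)oxy]-9-(2-methylpropanoyl)tricyclo[5.3.1.0^1,5]undec-8-ene-10,11-dione F4. Regioisomeric enol ethers would converge later.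
- Semihydrogenation (H2, Pd/CaCO3 poisoned with Pb(OAc)2, quinoline, EtOAc) should give (1R,3R,5R,7R)-3-ethenyl-4,4,7-trimethyl-8-[(2-methylbut-3-en-2-yl)oxy]-9-(2-methylpropanoyl)tricyclo[5.3.1.0^1,5]undec-8-ene-10,11-dione F5.
- A Claisen rearrangement in warm toluene delivers the allyl unit with transposition, that is as a linear prenyl group, to the C10 face anti to the C6–C7 bridge. The sequence comes back to the route at 19.

**Further compounds**
F1 | step 8 | (6S)-3,5-dihydroxy-6-methyl-6-(3-methylbut-2-en-1-yl)-2-(2-methylpropanoyl)-4-[(2E)-4-(phenylsulfanyl)but-2-en-1-yl]cyclohexa-2,4-dien-1-one | CC(C)C(=O)C1=C(O)C(C/C=C/CSc2ccccc2)=C(O)[C@](C)(CC=C(C)C)C1=O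
F2 | step 7 | 1-(2,2-diphenylethyl) 5-methyl (2S)-2-methyl-2-(3-methylbut-2-en-1-yl)-3-oxopentanedioate | COC(=O)CC(=O)[C@](C)(CC=C(C)C)C(=O)OCC(c1ccccc1)c1ccccc1
F3 | step 7 | 2,2-diphenylethyl (2S)-3-[2-ethenyl-1-(methoxycarbonyl)cyclopropyl]-2-methyl-2-(3-methylbut-2-en-1-yl)-3-oxopropanoate | COC(=O)C1(CC1C=C)C(=O)[C@](C)(CC=C(C)C)C(=O)OCC(c1ccccc1)c1ccccc1
F4 | step 9 | (1R,3R,5R,7R)-3-ethenyl-4,4,7-trimethyl-8-[(2-methylbut-3-yn-2-yl)oxy]-9-(2-methylpropanoyl)tricyclo[5.3.1.0^1,5]undec-8-ene-10,11-dione | C=C[C@H]1C[C@]23C(=O)[C@](C)(C[C@@H]2C1(C)C)C(OC(C)(C)C#C)=C(C(=O)C(C)C)C3=O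
F5 | step 9 | (1R,3R,5R,7R)-3-ethenyl-4,4,7-trimethyl-8-[(2-methylbut-3-en-2-yl)oxy]-9-(2-methylpropanoyl)tricyclo[5.3.1.0^1,5]undec-8-ene-10,11-dione | C=C[C@H]1C[C@]23C(=O)[C@](C)(C[C@@H]2C1(C)C)C(OC(C)(C)C=C)=C(C(=O)C(C)C)C3=O
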